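The ratio of isomer of the product to target in this flask is read here from a mean of the readings, before any rate law. The flask with 24 mM of substrate is the theta run carried on, and the epsilon run differs from it in charge.

| flask | substrate | remark | time |
|---|---|---|---|
| theta | 24 mM | the very flask that is asked about, followed so far |  |
| epsilon | 16 mM | run made earlier |  |
| flask | 24 mM |  | 20 h |

| run | time / h | isomer of the product / % | target / % |
|---|---|---|---|
| theta | 0.833 | 9.6 | 8.7 |
| theta | 2.50 | 19.0 | 19.9 |
| theta | 5.00 | 29.3 | 27.8 |
| theta | 8.00 | 32.0 | 32.0 |
| theta | 10.0 | 35.2 | 32.8 |
| epsilon | 0.667 | 8.7 | 8.8 |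
| epsilon | 1.33 | 13.4 | 13.7 |
| epsilon | 2.50 | 21.6 | 22.4 |
| epsilon | 4.00 | 26.3 | 27.8 |
| epsilon | 8.00 | 34.8 | 35.9 |

(each reading ± 1 percentage point)

- ratio of isomer of the product to target at 6.0 min
- ratio of isomer of the product to target at 20 h

- the numbers in the tables scatter by 1 percentage point (one standard deviation)

Both curves bend, yet their quotient can still hold, so each curve is replaced by its mean. The isomer readings of both runs, summed, over the target readings, summed, give ρ = 1.00. This split ratio, a selectivity factor, is the parts of isomer of the product formed per part of target.

One number serves if it moves with neither charge nor time. Theta alone reads 1.03 and epsilon alone 0.965, a gap of 0.0672 against a scatter of 0.0389, so it stays within two scatters. The earliest pair of readings gives 1.05, worth 0.114 either way, and the latest pair 1.02, a smaller difference than that scatter. This reckoning therefore puts both asked ratios at ρ, give or take one standard deviation of 0.0194.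

The forecast, 1.02 at 6.0 min and 1.05 at 20 h, starts from “Both products rise together from the earliest points” and stands above ρ at the later time.

The flask gives 0.998 at 6.0 min and 0.998 at 20 h.

    substrate ⇌ other conformer, settled at all times (K = 0.610)
    substrate → target (k = 0.220 h⁻¹)
    2 other conformer → homo dimer (k = 34.0 M⁻¹ h⁻¹)
    other conformer ⇌ third conformer (K = 0.0500, k = 0.720 h⁻¹)
    other conformer → isomer of the product (k = 0.360 h⁻¹)
    third conformer → third product (k = 0.600 h⁻¹)

In the flask, other conformer gives isomer of the product with a constant of 0.36 h⁻¹ and substrate gives target with a constant of 0.22 h⁻¹, at 0.61 of other conformer per substrate, so the two rates stand in the ratio 0.998. The neighbour flask with 60 mM of substrate ends with 26.2% of target, less than the 35.1% of the flask; ρ times that gives 26.2%, and the neighbour flask holds 26.2% of isomer of the product.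

The numbers in the tables stem from a simulated flask from invented constants, noise included.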